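The reading at 3.0 h set the decision: should the next charge of solid substrate be raised to bring more target by then, or kept? That hung on the level of dissolved substrate while solid remains.

| setting | elm | flask |
|---|---|---|
| solid substrate | 0.25 M | 0.25 M |
| reagent | 0.225 M | 0.225 M |
| remark | the very flask that is asked about, followed so far |  |
| time |  | 3.0 h |

elm run (percent of the solid substrate charged)

| time / min | target / % | solid substrate / % |
|---|---|---|
| 2.00 | 1.5 | 97.6 |
| 6.00 | 1.4 | 94.6 |
| 10.0 | 1.1 | 90.5 |
| 15.0 | 0.6 | 86.0 |
| 20.0 | 1.3 | 83.1 |
| 30.0 | 3.9 | 77.6 |
| 40.0 | 6.2 | 72.6 |

(standard deviation of a reading: 1 percentage point)

- a species is counted by the solid substrate in it: one side product counts as two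
- amounts and yields of target count crystals too
- given per volume of solution although it is solid: solid substrate, crystals
- the analysis behind the earlier runs scatters by 1 percentage point, standard deviation
- reactions considered so far: solid substrate <-> dissolved substrate; dissolved substrate + reagent -> target; 2 dissolved substrate -> side product; target <-> isomer of the product; crystals <-> target
- at the start none of the solid substrate is in solution
- dissolved substrate means what is dissolved; the solid is not counted in it
- the concentration of target that is asked is that of its free form alone

* concentration of target (only what is free in solution) at 3.0 h, in M
* concentration of solid substrate at 3.0 h, in M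
* concentration of side product at 3.0 h, in M
* concentration of dissolved substrate at 3.0 h, in M
* concentration of reagent at 3.0 h, in M

In the elm run the solid substrate went at 0.142 M/h up to 10.0 min, but at 0.0750 M/h from 30.0 min to 40.0 min. That is half the first rate, with 72.6% of the solid still there, so I read the rate as a gap to a solubility, not as a share of the solid. I took [dissolved substrate] as 0.0119 M early and, from solid lost less target, 0.0496 M late. Those two points gave a dissolving constant of 1.79 /h and a solubility of 0.0916 M.

The rise of target between the last two readings, which carries much of their scatter, gave a reagent constant of 3.27 /M/h.

Setting dissolving equal to use by reagent (a quasi-steady state) gives my holding level, the [dissolved substrate] at which the two balance. It is 0.0649 M at the charged reagent. That level takes [reagent] down to 0.119 M by the reading, and the level there is 0.0752 M. The charge of solid does not enter this reckoning while solid remains. By my reckoning, the reagent used plus this level leaves 0.0688 M of solid at the reading, so I kept the charge.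

The forecast stood at 0.05 M target, 0.06 M solid substrate, 0.012 M side product, 0.055 M dissolved substrate and 0.125 M reagent, with “dissolved substrate plateaus near 0.06 M”.

This flask gave 0.0769 M target, 0.0696 M solid substrate, 0.00507 M side product, 0.0712 M dissolved substrate and 0.126 M reagent.

    solid substrate ⇌ dissolved substrate, rate k1*(cs1 - [dissolved substrate]) while solid is left; crystals form when [dissolved substrate] > cs1 (solubility = 0.0920 M, k = 1.80 /h)
    dissolved substrate + reagent → target (k = 3.30 /M/h)
    2 dissolved substrate → side product (k = 0.460 /M/h)
    target ⇌ isomer of the product (K = 0.540, k = 0.300 /h)
    crystals ⇌ target, rate k5*(cs5 - [target]) while solid is left; crystals form when [target] > cs5 (solubility = 0.130 M, k = 4.40 /h)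

Part of what kept [target] at 0.0769 M in this flask was the low solubility of dissolved substrate, acting together with the time given: without that limit the run reached 0.110 M, and left until 30.0 h it reached 0.130 M. For the neighbour flask charged with 0.62 M of solid substrate, my holding level stays 0.0752 M, and my reckoning leaves 0.439 M of solid. That flask gave 0.440 M of solid and 0.0769 M target.

The readings are calculated for an exercise; scatter was added.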